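## The problem

The target, CNP0247177.1, is a bisabolane-type bis-angelate built on a single carbocycle: a 2-methylcyclohexanone, numbered here C1 (C=O), C2 (quaternary, methyl), C3, C4 (CH2), C5 and C6, with an epoxide across C2–C3 and an angelate on C6. C5 carries a 1,1-disubstituted alkene (C2′, methylene C1′) that continues into a chain with a second angelate at C3′ and a 2,2-dimethyloxirane at C5′–C6′, so the skeleton is one ring with one appended chain. Six stereocentres must be set: 2R, 3R, 5R and 6R in the ring and 3′S and 5′R in the chain. The C6 ester is trans to the C5 side chain, and the ring epoxide oxygen is cis to the side chain and trans to the ester, which is the face a nucleophilic enone epoxidation would avoid. C5 can set C6 through 1,2-induction on an enolate, and C5 and C6 together can set a temporary C1 carbinol that delivers the epoxide oxygen, whereas C3′ and C5′ are insulated from the ring by sp2 and CH2 carbons and need reagent control, as does C5 relative to C3′. The fragile groups are the two (Z)-2-methylbut-2-enoates, which isomerise to tiglates under nucleophilic acylation and migrate under base, the α-acyloxy-α′,β′-epoxy ketone, which is base-labile and epimerisable at C6, the acid-sensitive trisubstituted epoxide, and the allylic C3′ ester, which low-valent metals would ionise. The enabling feature is that C1, C6, C5 and C4 are the four carbons of a 3-substituted cyclobutanone once C1 and C4 are joined, while C2–C3 with its methyl is propyne. C5 is then the prochiral carbon of a locally symmetric four-membered ketone, and the C2=C3 alkene left by the ring expansion is the handle for the epoxide.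

## Retrosynthesis

**Ring epoxide and C1.** Target 23 is taken back to cis-epoxy alcohol 22 by adjusting only the oxidation level at C1. The two C–O bonds of the ring epoxide are then cut, through epoxysilane 21, to allylic alcohol 20, and 20 is traced to enone 19. Direct peroxide epoxidation of an enone was rejected because hydroperoxide adds to C3 anti to the C5 substituent, which is the wrong face. A C1 hydroxyl cis to the side chain delivers oxygen to the correct face instead. The forward steps must give the C1 alcohol trans to the C6 ester, a syn-directed epoxidation of a tetrasubstituted alkene, and a mild oxidation.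

**Silicon.** The C3 silyl group is kept until 21 and removed there (21 to 22). As a β-silyl enone it is inert to acid, acylation and dioxirane, and no reliable protodesilylation exists at that stage. Once C3 is an epoxide carbon, fluoride cleaves the C–Si bond through an oxiranyl anion with retention. This costs one step but uses a known reaction at the point where it is easy.

**Esters and side-chain epoxide.** 19 is cut at the C5′–C6′ epoxide to triene 18. At the enone stage the prenyl alkene is the only electron-rich, unhindered alkene, so a Shi epoxidation is chemoselective. 18 is cut at both ester C–O bonds to diol 16 and two equivalents of angelic acid 17. Installing both esters in one operation, before the reduction, lets them serve as protecting groups for the rest of the route and avoids acylating a hydroxy epoxy ketone at the end. 16 comes from silyl ether 15, and 15 from 13 by cutting the C6–O bond: enolate oxidation anti to the C5 substituent.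

**Key disconnection.** 13 is cut at C1–C2 and C3–C4 into cyclobutanone 11 and 1-(trimethylsilyl)propyne 12. Compared with ring closures at a single bond, this cut removes the ring and the C5 stereocentre together and leaves a four-membered ketone bearing the complete side chain. The forward reaction must select one of two diastereotopic C1–CH2 bonds (ligand control) and one alkyne orientation (silyl control). It must also tolerate an allylic silyl ether and two alkenes. An allylic ester would not survive zerovalent nickel, hence the silyl ether at C3′.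

**Side chain.** 11 is the deprotected form of ketal 10, the silyl ether of alcohol 9. 9 is cut at C2′–C3′ into 2-iodoalkene 6 and aldehyde 8. A chromium-mediated coupling is neutral, aldehyde-selective and does not isomerise the β,γ-unsaturated aldehyde; a chiral chromium complex sets 3′S.

**Small fragments.** 6 comes from alkyne 4 by Markovnikov hydrometalation–iodination, 4 from ester 2 by reduction and one-carbon homologation, and 2 from 3-oxocyclobutane-1-carboxylic acid 1. Aldehyde 8 comes from alcohol 7 by oxidation.

## Roads not taken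

Alternative 1: ring-closing metathesis at C2=C3.
- Cut and key step: dienone A1 (isopropenyl ketone at C1, allyl group on C5, silyl ethers at C6 and C3′, side-chain epoxide in place) would be closed to enone A2 with the second-generation Grubbs catalyst RuCl2(H2IMes)(PCy3)(=CHPh).
- Merits: this is a fully known reaction type that creates no stereocentre, and A2 has no ring silicon. The chosen key step is unproven, so here the alternative is clearly safer.
- Weak points: A1 carries a third 1,1-disubstituted alkene that can compete. The anti C5/C6 pair, C3′ and C5′ must all be made in an acyclic series. A2 still needs the reduction, directed epoxidation and oxidation sequence, and in addition the exchange of two silyl ethers for angelates on a late, base-sensitive α-oxygenated ketone.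
- Comparison: the chosen plan has a much shorter approach to the cyclohexenone and installs the esters early on a robust enone. It pays for this with one speculative step backed by a fallback.

Alternative 2: allylsilane–aldehyde cyclisation at C5–C6.
- Cut and key step: aldehyde A3 (C6 aldehyde, C1 p-methoxybenzyl ether, (Z)-C2=C3 alkene, allylsilane terminating at C5) would cyclise on SnCl4 through a chelate to cyclohexenol A4, forming C5–C6 and releasing the C1′ methylene.
- Merits: one known step makes the ring, two stereocentres (C5, C6) and the exocyclic alkene, with the C1 oxygen already in place. It therefore does more stereochemical work than the chosen key step, which sets only C5.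
- Weak points: a strong Lewis acid meets an allylic silyl ether and a prenyl alkene. C1 in A3 is both allylic and α to the aldehyde, so it is epimerisable. A3 itself needs two trisubstituted alkenes of defined geometry. A4 requires protecting-group changes (ether cleavage at C1, esterification at C6 and C3′) before the epoxide can be introduced.
- Comparison: the chosen plan uses simpler, mostly achiral precursors and neutral conditions throughout the ring-forming stage.

Key step: step 8

Assumption: the sense of induction of the chiral ligands in steps 5 and 8 cannot be predicted with confidence; the ligand antipode that gives (3S)-9 and (5R)-13 is taken, both antipodes being accessible.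

## Route

Step 1
Reactants: 1 3-oxocyclobutane-1-carboxylic acid
Product: 2 methyl 3,3-dimethoxycyclobutane-1-carboxylate
Conditions: HC(OMe)3, MeOH, p-toluenesulfonic acid monohydrate (cat.), reflux
Reagents that add atoms: methanol, CO; trimethyl orthoformate, COC(OC)OC
Why: Fischer esterification and acid-catalysed ketalisation run together, the orthoester consuming the water; the ketal shields the strained ketone from the hydride and base of the next steps.

Step 2
Reactants: 2 methyl 3,3-dimethoxycyclobutane-1-carboxylate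
Product: 4 3-ethynyl-1,1-dimethoxycyclobutane, via 3,3-dimethoxycyclobutane-1-carbaldehyde 3 (not isolated)
Conditions: i-Bu2AlH, CH2Cl2, −78 °C; then MeOH, K2CO3, dimethyl (1-diazo-2-oxopropyl)phosphonate, −78 °C → rt
Reagents that add atoms: dimethyl (1-diazo-2-oxopropyl)phosphonate, CC(=O)C(=[N+]=[N-])P(=O)(OC)OC
Why: Partial ester reduction stops at the aluminium hemiacetal at low temperature, and the aldehyde released by methanol undergoes Seyferth–Gilbert homologation with the Ohira–Bestmann reagent in the same flask, so the volatile aldehyde is never handled.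

Step 3
Reactants: 4 3-ethynyl-1,1-dimethoxycyclobutane
Product: 6 3-(1-iodoethenyl)-1,1-dimethoxycyclobutane, via [1-(3,3-dimethoxycyclobutyl)ethenyl]bis(2-methylpropyl)alumane 5 (not isolated)
Conditions: NiCl2(dppp) (3 mol %), i-Bu2AlH, THF, 0 °C → rt; then N-iodosuccinimide, 0 °C
Reagents that add atoms: N-iodosuccinimide, O=C1CCC(=O)N1I
Why: Nickel-catalysed α-selective hydroalumination of a terminal alkyne places aluminium on the internal carbon, and iodinolysis of the C–Al bond gives the 2-iodo-1-alkene; the conditions are neutral, so the ketal survives where protic hydroiodination would cleave it.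

Step 4
Reactants: 7 4-methylpent-3-en-1-ol
Product: 8 4-methylpent-3-enal
Conditions: Dess–Martin periodinane, pyridine, CH2Cl2, 0 °C → rt; used at once as a solution
Reagents that add atoms: none
Why: Dess–Martin oxidation under buffered, non-basic conditions gives the β,γ-unsaturated aldehyde without moving the alkene into conjugation.

Step 5
Reactants: 6 3-(1-iodoethenyl)-1,1-dimethoxycyclobutane; 8 4-methylpent-3-enal
Product: 9 (3S)-2-(3,3-dimethoxycyclobutyl)-6-methylhepta-1,5-dien-3-ol
Conditions: CrCl2 (10 mol %), chiral valinol-derived 2-(2-sulfonamidoaryl)oxazoline ligand (11 mol %), Et3N; NiCl2(2,9-dimethyl-1,10-phenanthroline) (2 mol %), Mn, LiCl, Cp2ZrCl2, MeCN, rt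
Reagents that add atoms: none
Why: Catalytic asymmetric Nozaki–Hiyama–Kishi coupling: nickel activates the C–I bond, the alkenyl group passes to chromium and adds to the aldehyde only, Cp2ZrCl2 frees the chromium alkoxide and Mn returns divalent chromium. C3′ is set by the chiral sulfonamide ligand on chromium; the neutral medium leaves the ketal and the skipped alkene alone.

Step 6
Reactants: 9 (3S)-2-(3,3-dimethoxycyclobutyl)-6-methylhepta-1,5-dien-3-ol
Product: 10 tert-butyl{[(3S)-2-(3,3-dimethoxycyclobutyl)-6-methylhepta-1,5-dien-3-yl]oxy}dimethylsilane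
Conditions: TBSCl, imidazole, DMF, rt
Reagents that add atoms: tert-butyldimethylsilyl chloride, CC(C)(C)[Si](C)(C)Cl
Why: Standard silylation of a secondary allylic alcohol under basic conditions that do not touch the ketal; a silyl ether is not ionised by zerovalent nickel in step 8, as an ester would be.

Step 7
Reactants: 10 tert-butyl{[(3S)-2-(3,3-dimethoxycyclobutyl)-6-methylhepta-1,5-dien-3-yl]oxy}dimethylsilane
Product: 11 3-[(3S)-3-{[tert-butyl(dimethyl)silyl]oxy}-6-methylhepta-1,5-dien-2-yl]cyclobutan-1-one
Conditions: p-toluenesulfonic acid monohydrate (10 mol %), acetone/H2O (10:1), rt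
Reagents that add atoms: water, O
Why: Mild acid-catalysed ketal hydrolysis; a secondary tert-butyldimethylsilyl ether and the alkenes tolerate catalytic sulfonic acid in wet acetone at room temperature.

Step 8
Reactants: 11 3-[(3S)-3-{[tert-butyl(dimethyl)silyl]oxy}-6-methylhepta-1,5-dien-2-yl]cyclobutan-1-one; 12 1-(trimethylsilyl)propyne
Product: 13 (5R)-5-[(3S)-3-{[tert-butyl(dimethyl)silyl]oxy}-6-methylhepta-1,5-dien-2-yl]-2-methyl-3-(trimethylsilyl)cyclohex-2-en-1-one
Conditions: Ni(cod)2 (10 mol %), TADDOL-derived N,N-dimethylphosphoramidite ligand (20 mol %), 12 (3 equiv), toluene, 80–100 °C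
Reagents that add atoms: none
Why: Proposed new method: zerovalent nickel joins the ketone C=O and alkyne 12 by oxidative cyclisation to a spiro oxanickelacyclopentene with the methyl-bearing carbon bonded to C1 and the silyl-bearing carbon on nickel; strain-driven β-carbon elimination of one C1–CH2 bond opens it to a seven-membered nickelacycle, and reductive elimination forms C3–C4 and returns zerovalent nickel. The closest known reaction type is the Ni(cod)2/trialkylphosphine-catalysed intermolecular insertion of internal alkynes into 3-substituted cyclobutanones, together with enantioselective intramolecular insertions into cyclobutanones; a ligand-controlled intermolecular choice between the two C1–CH2 bonds has not been shown. The six-membered ring arises by formal [4+2] two-atom expansion of the four-membered ring (C1–C2 and C3–C4 formed, one C1–C4 bond broken) and not by cyclisation of a chain, so no ring-closure mode applies. The only new stereocentre, C5, is the former prochiral C3 of the cyclobutanone, and it is fixed in the β-carbon elimination by the chiral phosphoramidite on nickel; the remote C3′ centre cannot steer this but makes the two outcomes diastereomers that can be assayed and separated. Regioselectivity is secured by the silyl group, which takes the position α to nickel in the oxidative cyclisation for steric and electronic reasons, so methyl ends on C2 and silicon on C3. Chemoselectivity rests on the substrate: the silyl ether is no leaving group for nickel, neither alkene can reach the carbonyl, and 12 is slow to cyclotrimerise.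

Step 9
Reactants: 13 (5R)-5-[(3S)-3-{[tert-butyl(dimethyl)silyl]oxy}-6-methylhepta-1,5-dien-2-yl]-2-methyl-3-(trimethylsilyl)cyclohex-2-en-1-one
Product: 15 (5R,6R)-5-[(3S)-3-{[tert-butyl(dimethyl)silyl]oxy}-6-methylhepta-1,5-dien-2-yl]-6-hydroxy-2-methyl-3-(trimethylsilyl)cyclohex-2-en-1-one, via potassium dienolate 14 (not isolated)
Conditions: KN(SiMe3)2, THF, −78 °C; then 3-phenyl-2-(phenylsulfonyl)oxaziridine, −78 °C; aq. NH4Cl
Reagents that add atoms: 3-phenyl-2-(phenylsulfonyl)oxaziridine, O=S(=O)(c1ccccc1)N1OC1c1ccccc1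
Why: Kinetic α′-deprotonation gives the cross-conjugated enolate, which is hydroxylated by the N-sulfonyloxaziridine (Davis oxidation); the oxidant approaches C6 anti to the adjacent C5 substituent, so the hydroxyl is trans to the side chain, and the reagent does not epoxidise the alkenes.

Step 10
Reactants: 15 (5R,6R)-5-[(3S)-3-{[tert-butyl(dimethyl)silyl]oxy}-6-methylhepta-1,5-dien-2-yl]-6-hydroxy-2-methyl-3-(trimethylsilyl)cyclohex-2-en-1-one
Product: 16 (5R,6R)-6-hydroxy-5-[(3S)-3-hydroxy-6-methylhepta-1,5-dien-2-yl]-2-methyl-3-(trimethylsilyl)cyclohex-2-en-1-one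
Conditions: HF·pyridine, pyridine, THF, 0 °C → rt
Reagents that add atoms: none
Why: Buffered hydrogen fluoride cleaves the O–Si bond but not the C–Si bond of the electron-poor β-silyl enone, so only the silyl ether is removed; no epoxide is present yet.

Step 11
Reactants: 16 (5R,6R)-6-hydroxy-5-[(3S)-3-hydroxy-6-methylhepta-1,5-dien-2-yl]-2-methyl-3-(trimethylsilyl)cyclohex-2-en-1-one; 17 angelic acid, (2Z)-2-methylbut-2-enoic acid
Product: 18 (1R,6R)-3-methyl-6-{(3S)-6-methyl-3-[(2Z)-2-methylbut-2-enoyloxy]hepta-1,5-dien-2-yl}-2-oxo-4-(trimethylsilyl)cyclohex-3-en-1-yl (2Z)-2-methylbut-2-enoate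
Conditions: 17 (5 equiv), 2,4,6-trichlorobenzoyl chloride (5 equiv), Et3N, toluene, rt; then 16, 75 °C
Reagents that add atoms: angelic acid (the second equivalent of 17, which supplies the second angeloyl group), C/C=C(/C)C(=O)O
Why: Yamaguchi-type mixed-anhydride esterification run without a nucleophilic pyridine catalyst, the established way to make angelates of hindered secondary alcohols without Z→E isomerisation. Both hydroxyls are secondary and each takes one angeloyl group from the preformed mixed anhydride, so two equivalents of 17 are incorporated in one operation; the trans C5/C6 arrangement is the more stable one, so the warm amine base does not erode C6.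

Step 12
Reactants: 18 (1R,6R)-3-methyl-6-{(3S)-6-methyl-3-[(2Z)-2-methylbut-2-enoyloxy]hepta-1,5-dien-2-yl}-2-oxo-4-(trimethylsilyl)cyclohex-3-en-1-yl (2Z)-2-methylbut-2-enoate
Product: 19 (1R,6R)-6-{(3S)-4-[(2R)-3,3-dimethyloxiran-2-yl]-3-[(2Z)-2-methylbut-2-enoyloxy]but-1-en-2-yl}-3-methyl-2-oxo-4-(trimethylsilyl)cyclohex-3-en-1-yl (2Z)-2-methylbut-2-enoate
Conditions: 1,2:4,5-di-O-isopropylidene-β-D-erythro-2,3-hexodiulo-2,6-pyranose (Shi ketone, 30 mol %), KHSO5 (as 2KHSO5·KHSO4·K2SO4), K2CO3, Bu4NHSO4, MeCN/CH2(OMe)2, aq. Na2B4O7/Na2EDTA buffer, 0 °C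
Reagents that add atoms: potassium peroxymonosulfate, [K+].[O-]S(=O)(=O)OO
Why: Shi epoxidation through a chiral dioxirane and a spiro transition state; the D-fructose-derived ketone gives the R epoxide from a 2-methylalk-2-ene terminus (C5′). Only the electron-rich trisubstituted alkene reacts: the enoates and the β-silyl enone are electron-poor, and the 1,1-disubstituted alkene is deactivated by its allylic ester.

Step 13
Reactants: 19 (1R,6R)-6-{(3S)-4-[(2R)-3,3-dimethyloxiran-2-yl]-3-[(2Z)-2-methylbut-2-enoyloxy]but-1-en-2-yl}-3-methyl-2-oxo-4-(trimethylsilyl)cyclohex-3-en-1-yl (2Z)-2-methylbut-2-enoate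
Product: 20 (1R,2R,6R)-6-{(3S)-4-[(2R)-3,3-dimethyloxiran-2-yl]-3-[(2Z)-2-methylbut-2-enoyloxy]but-1-en-2-yl}-2-hydroxy-3-methyl-4-(trimethylsilyl)cyclohex-3-en-1-yl (2Z)-2-methylbut-2-enoate
Conditions: NaBH4, CeCl3·7H2O, MeOH, −78 °C
Reagents that add atoms: none
Why: Luche 1,2-reduction: in the half-chair with the C5 and C6 substituents equatorial, hydride enters C1 along the axial trajectory, giving the equatorial carbinol trans to the C6 ester and cis to the C5 side chain; esters and epoxide are inert at this temperature.

Step 14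
Reactants: 20 (1R,2R,6R)-6-{(3S)-4-[(2R)-3,3-dimethyloxiran-2-yl]-3-[(2Z)-2-methylbut-2-enoyloxy]but-1-en-2-yl}-2-hydroxy-3-methyl-4-(trimethylsilyl)cyclohex-3-en-1-yl (2Z)-2-methylbut-2-enoate
Product: 21 (1S,2S,3R,4R,6S)-4-{(3S)-4-[(2R)-3,3-dimethyloxiran-2-yl]-3-[(2Z)-2-methylbut-2-enoyloxy]but-1-en-2-yl}-2-hydroxy-1-methyl-6-(trimethylsilyl)-7-oxabicyclo[4.1.0]heptan-3-yl (2Z)-2-methylbut-2-enoate
Conditions: VO(acac)2 (5 mol %), t-BuOOH (decane solution), CH2Cl2, 0 °C → rt
Reagents that add atoms: tert-butyl hydroperoxide, CC(C)(C)OO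
Why: Hydroxyl-directed vanadium-catalysed epoxidation: the peroxide is delivered within the vanadate ester of the C1 alcohol to the same face, so C2 and C3 are set syn to the C1 oxygen and cis to the side chain; alkenes without a bound hydroxyl (methylene, enoates) are left.

Step 15
Reactants: 21 (1S,2S,3R,4R,6S)-4-{(3S)-4-[(2R)-3,3-dimethyloxiran-2-yl]-3-[(2Z)-2-methylbut-2-enoyloxy]but-1-en-2-yl}-2-hydroxy-1-methyl-6-(trimethylsilyl)-7-oxabicyclo[4.1.0]heptan-3-yl (2Z)-2-methylbut-2-enoate
Product: 22 (1S,2S,3R,4R,6R)-4-{(3S)-4-[(2R)-3,3-dimethyloxiran-2-yl]-3-[(2Z)-2-methylbut-2-enoyloxy]but-1-en-2-yl}-2-hydroxy-1-methyl-7-oxabicyclo[4.1.0]heptan-3-yl (2Z)-2-methylbut-2-enoate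
Conditions: Bu4NF (1.2 equiv), moist THF, 0 °C
Reagents that add atoms: none
Why: Fluoride-induced protodesilylation of an α,β-epoxysilane, a reaction known for 3-silyl-2,3-epoxy alcohols: the silicate releases a configurationally stable oxiranyl anion that is protonated with retention, so C3 keeps its epoxide face; low temperature and near-stoichiometric fluoride limit ester migration.

Step 16
Reactants: 22 (1S,2S,3R,4R,6R)-4-{(3S)-4-[(2R)-3,3-dimethyloxiran-2-yl]-3-[(2Z)-2-methylbut-2-enoyloxy]but-1-en-2-yl}-2-hydroxy-1-methyl-7-oxabicyclo[4.1.0]heptan-3-yl (2Z)-2-methylbut-2-enoate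
Product: 23 (1R,3R,4R,6R)-4-{(3S)-4-[(2R)-3,3-dimethyloxiran-2-yl]-3-[(2Z)-2-methylbut-2-enoyloxy]but-1-en-2-yl}-1-methyl-2-oxo-7-oxabicyclo[4.1.0]heptan-3-yl (2Z)-2-methylbut-2-enoate
Conditions: Dess–Martin periodinane, pyridine, CH2Cl2, 0 °C → rt
Reagents that add atoms: none
Why: Dess–Martin oxidation of the secondary epoxy alcohol under buffered, non-basic conditions leaves both epoxides, both angelates and the epimerisable C6 centre untouched and gives the target.

## Compound list

1 | 3-oxocyclobutane-1-carboxylic acid | O=C1CC(C1)C(=O)O | starting material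
2 | methyl 3,3-dimethoxycyclobutane-1-carboxylate | COC(=O)C1CC(OC)(OC)C1 | intermediate
3 | 3,3-dimethoxycyclobutane-1-carbaldehyde (not isolated) | O=CC1CC(OC)(OC)C1 | intermediate
4 | 3-ethynyl-1,1-dimethoxycyclobutane | C#CC1CC(OC)(OC)C1 | intermediate
5 | [1-(3,3-dimethoxycyclobutyl)ethenyl]bis(2-methylpropyl)alumane (not isolated) | C=C(C1CC(OC)(OC)C1)[Al](CC(C)C)CC(C)C | intermediate
6 | 3-(1-iodoethenyl)-1,1-dimethoxycyclobutane | C=C(I)C1CC(OC)(OC)C1 | intermediate
7 | 4-methylpent-3-en-1-ol | CC(C)=CCCO | starting material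
8 | 4-methylpent-3-enal | CC(C)=CCC=O | intermediate
9 | (3S)-2-(3,3-dimethoxycyclobutyl)-6-methylhepta-1,5-dien-3-ol | C=C([C@H](CC=C(C)C)O)C1CC(OC)(OC)C1 | intermediate
10 | tert-butyl{[(3S)-2-(3,3-dimethoxycyclobutyl)-6-methylhepta-1,5-dien-3-yl]oxy}dimethylsilane | C=C([C@H](CC=C(C)C)O[Si](C)(C)C(C)(C)C)C1CC(OC)(OC)C1 | intermediate
11 | 3-[(3S)-3-{[tert-butyl(dimethyl)silyl]oxy}-6-methylhepta-1,5-dien-2-yl]cyclobutan-1-one | C=C([C@H](CC=C(C)C)O[Si](C)(C)C(C)(C)C)C1CC(=O)C1 | intermediate
12 | 1-(trimethylsilyl)propyne | CC#C[Si](C)(C)C | starting material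
13 | (5R)-5-[(3S)-3-{[tert-butyl(dimethyl)silyl]oxy}-6-methylhepta-1,5-dien-2-yl]-2-methyl-3-(trimethylsilyl)cyclohex-2-en-1-one | C=C([C@H](CC=C(C)C)O[Si](C)(C)C(C)(C)C)[C@H]1CC([Si](C)(C)C)=C(C)C(=O)C1 | intermediate
14 | potassium (3S)-3-[(3S)-3-{[tert-butyl(dimethyl)silyl]oxy}-6-methylhepta-1,5-dien-2-yl]-6-methyl-5-(trimethylsilyl)cyclohexa-1,5-dien-1-olate, the C1–C6 enolate of 13 (not isolated) | C=C([C@H](CC=C(C)C)O[Si](C)(C)C(C)(C)C)[C@H]1CC([Si](C)(C)C)=C(C)C([O-])=C1.[K+] | intermediate
15 | (5R,6R)-5-[(3S)-3-{[tert-butyl(dimethyl)silyl]oxy}-6-methylhepta-1,5-dien-2-yl]-6-hydroxy-2-methyl-3-(trimethylsilyl)cyclohex-2-en-1-one | C=C([C@H](CC=C(C)C)O[Si](C)(C)C(C)(C)C)[C@H]1CC([Si](C)(C)C)=C(C)C(=O)[C@@H]1O | intermediate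
16 | (5R,6R)-6-hydroxy-5-[(3S)-3-hydroxy-6-methylhepta-1,5-dien-2-yl]-2-methyl-3-(trimethylsilyl)cyclohex-2-en-1-one | C=C([C@H](CC=C(C)C)O)[C@H]1CC([Si](C)(C)C)=C(C)C(=O)[C@@H]1O | intermediate
17 | angelic acid, (2Z)-2-methylbut-2-enoic acid | C/C=C(/C)C(=O)O | starting material
18 | (1R,6R)-3-methyl-6-{(3S)-6-methyl-3-[(2Z)-2-methylbut-2-enoyloxy]hepta-1,5-dien-2-yl}-2-oxo-4-(trimethylsilyl)cyclohex-3-en-1-yl (2Z)-2-methylbut-2-enoate | C=C([C@H](CC=C(C)C)OC(=O)/C(C)=C\C)[C@H]1CC([Si](C)(C)C)=C(C)C(=O)[C@@H]1OC(=O)/C(C)=C\C | intermediate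
19 | (1R,6R)-6-{(3S)-4-[(2R)-3,3-dimethyloxiran-2-yl]-3-[(2Z)-2-methylbut-2-enoyloxy]but-1-en-2-yl}-3-methyl-2-oxo-4-(trimethylsilyl)cyclohex-3-en-1-yl (2Z)-2-methylbut-2-enoate | C=C([C@H](C[C@H]1OC1(C)C)OC(=O)/C(C)=C\C)[C@H]1CC([Si](C)(C)C)=C(C)C(=O)[C@@H]1OC(=O)/C(C)=C\C | intermediate
20 | (1R,2R,6R)-6-{(3S)-4-[(2R)-3,3-dimethyloxiran-2-yl]-3-[(2Z)-2-methylbut-2-enoyloxy]but-1-en-2-yl}-2-hydroxy-3-methyl-4-(trimethylsilyl)cyclohex-3-en-1-yl (2Z)-2-methylbut-2-enoate | C=C([C@H](C[C@H]1OC1(C)C)OC(=O)/C(C)=C\C)[C@H]1CC([Si](C)(C)C)=C(C)[C@@H](O)[C@@H]1OC(=O)/C(C)=C\C | intermediate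
21 | (1S,2S,3R,4R,6S)-4-{(3S)-4-[(2R)-3,3-dimethyloxiran-2-yl]-3-[(2Z)-2-methylbut-2-enoyloxy]but-1-en-2-yl}-2-hydroxy-1-methyl-6-(trimethylsilyl)-7-oxabicyclo[4.1.0]heptan-3-yl (2Z)-2-methylbut-2-enoate | C=C([C@H](C[C@H]1OC1(C)C)OC(=O)/C(C)=C\C)[C@H]1C[C@@]2([Si](C)(C)C)O[C@@]2(C)[C@@H](O)[C@@H]1OC(=O)/C(C)=C\C | intermediate
22 | (1S,2S,3R,4R,6R)-4-{(3S)-4-[(2R)-3,3-dimethyloxiran-2-yl]-3-[(2Z)-2-methylbut-2-enoyloxy]but-1-en-2-yl}-2-hydroxy-1-methyl-7-oxabicyclo[4.1.0]heptan-3-yl (2Z)-2-methylbut-2-enoate | C=C([C@H](C[C@H]1OC1(C)C)OC(=O)/C(C)=C\C)[C@H]1C[C@H]2O[C@@]2(C)[C@@H](O)[C@@H]1OC(=O)/C(C)=C\C | intermediate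
23 | (1R,3R,4R,6R)-4-{(3S)-4-[(2R)-3,3-dimethyloxiran-2-yl]-3-[(2Z)-2-methylbut-2-enoyloxy]but-1-en-2-yl}-1-methyl-2-oxo-7-oxabicyclo[4.1.0]heptan-3-yl (2Z)-2-methylbut-2-enoate | C=C([C@H](C[C@H]1OC1(C)C)OC(=O)/C(C)=C\C)[C@H]1C[C@H]2O[C@@]2(C)C(=O)[C@@H]1OC(=O)/C(C)=C\C | target

## Step count and risks

Total step count: 16. Longest linear sequence: 15 steps (steps 1–3 and 5–16, from 1 to 23); step 4 is a one-step side branch.

**Step 8 (key step).** The most likely failure is poor discrimination between the two C1–CH2 bonds in the β-carbon elimination, because the ligand contacts that distinguish them are far from the C3 substituent and the existing C3′ centre may be mismatched with the ligand. Slow turnover with the hindered silylalkyne is the second concern. Fallback: starting from 11, run the known achiral intermolecular alkyne insertion with Ni(cod)2/PCy3 in toluene at 100 °C and give up diastereotopic-bond control. Because C3′ is already set, this gives 13 together with its C5 epimer, (5S)-5-[(3S)-3-{[tert-butyl(dimethyl)silyl]oxy}-6-methylhepta-1,5-dien-2-yl]-2-methyl-3-(trimethylsilyl)cyclohex-2-en-1-one F1, as diastereomers. These are separated by chromatography and the route is rejoined at 13, at the cost of about half the material.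

**Step 15.** Under fluoride the C1 alkoxide can attack the neighbouring C6 ester, causing acyl migration between O6 and O1. C–Si cleavage at a fully substituted epoxide carbon may also be slow enough to let this compete, since the C1 hydroxyl cannot reach silicon to assist. Fallback: starting from 21, reverse the order so that no free hydroxyl is present. Dess–Martin oxidation gives the silylated epoxy ketone, (1S,3R,4R,6S)-4-{(3S)-4-[(2R)-3,3-dimethyloxiran-2-yl]-3-[(2Z)-2-methylbut-2-enoyloxy]but-1-en-2-yl}-1-methyl-2-oxo-6-(trimethylsilyl)-7-oxabicyclo[4.1.0]heptan-3-yl (2Z)-2-methylbut-2-enoate F2. Its C–Si bond, now β to the carbonyl, is cleaved with tris(dimethylamino)sulfonium difluorotrimethylsilicate in moist DMF, and the route is rejoined directly at 23.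

**Step 13.** Facial selectivity of hydride delivery could be eroded or reversed by the polar C6 ester, and the wrong C1 epimer would steer the epoxide to the wrong face. Fallback: starting from 19, if the reduction gives the C1 epimer, (1R,2S,6R)-6-{(3S)-4-[(2R)-3,3-dimethyloxiran-2-yl]-3-[(2Z)-2-methylbut-2-enoyloxy]but-1-en-2-yl}-2-hydroxy-3-methyl-4-(trimethylsilyl)cyclohex-3-en-1-yl (2Z)-2-methylbut-2-enoate F3, invert it by Mitsunobu reaction with chloroacetic acid (PPh3, diisopropyl azodicarboxylate). The cis C6 ester cannot participate and the silylated C3 blocks allylic transposition. This gives the chloroacetate, (1R,2R,6R)-2-[(chloroacetyl)oxy]-6-{(3S)-4-[(2R)-3,3-dimethyloxiran-2-yl]-3-[(2Z)-2-methylbut-2-enoyloxy]but-1-en-2-yl}-3-methyl-4-(trimethylsilyl)cyclohex-3-en-1-yl (2Z)-2-methylbut-2-enoate F4, which thiourea/NaHCO3 in ethanol cleaves selectively in the presence of the angelates. The route is rejoined at 20.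

**Step 11.** Geometric isomerisation of the activated angelate to the tiglate, or incomplete acylation of the hindered α-ketol so that only one of the two hydroxyls is esterified, is the risk. Fallback: starting from 16, build the Z-enoates on the substrate instead of transferring them. Acylate both hydroxyls with 2-[bis(2,2,2-trifluoroethoxy)phosphoryl]propanoic acid (DCC, DMAP) to give the bis-phosphonate, (1R,6R)-6-{(3S)-3-({2-[bis(2,2,2-trifluoroethoxy)phosphoryl]propanoyl}oxy)-6-methylhepta-1,5-dien-2-yl}-3-methyl-2-oxo-4-(trimethylsilyl)cyclohex-3-en-1-yl 2-[bis(2,2,2-trifluoroethoxy)phosphoryl]propanoate F5. A double Still–Gennari olefination with acetaldehyde (KN(SiMe3)2, 18-crown-6, THF, −78 °C) then forms both Z-trisubstituted esters, and the route is rejoined at 18.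

**Step 5.** Enantioselectivity may be insufficient for a 2-iodoalkene with a branched α-substituent and an unbranched aldehyde, and the aldehyde may isomerise before coupling. Fallback: starting from 6 and 8, couple without the chiral ligand (CrCl2, catalytic NiCl2, DMF) to the racemic alcohol, rac-2-(3,3-dimethoxycyclobutyl)-6-methylhepta-1,5-dien-3-ol F6. Oxidise with Dess–Martin periodinane to the enone, 2-(3,3-dimethoxycyclobutyl)-6-methylhepta-1,5-dien-3-one F7. Reduce with BH3·SMe2 and the (R)-configured B-methyl oxazaborolidine (Corey–Bakshi–Shibata reduction, the branched alkenyl group acting as the large substituent), and rejoin the route at 9.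

## Further compounds

F1 | step 8 | (5S)-5-[(3S)-3-{[tert-butyl(dimethyl)silyl]oxy}-6-methylhepta-1,5-dien-2-yl]-2-methyl-3-(trimethylsilyl)cyclohex-2-en-1-one | C=C([C@H](CC=C(C)C)O[Si](C)(C)C(C)(C)C)[C@@H]1CC([Si](C)(C)C)=C(C)C(=O)C1
F2 | step 15 | (1S,3R,4R,6S)-4-{(3S)-4-[(2R)-3,3-dimethyloxiran-2-yl]-3-[(2Z)-2-methylbut-2-enoyloxy]but-1-en-2-yl}-1-methyl-2-oxo-6-(trimethylsilyl)-7-oxabicyclo[4.1.0]heptan-3-yl (2Z)-2-methylbut-2-enoate | C=C([C@H](C[C@H]1OC1(C)C)OC(=O)/C(C)=C\C)[C@H]1C[C@@]2([Si](C)(C)C)O[C@@]2(C)C(=O)[C@@H]1OC(=O)/C(C)=C\C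
F3 | step 13 | (1R,2S,6R)-6-{(3S)-4-[(2R)-3,3-dimethyloxiran-2-yl]-3-[(2Z)-2-methylbut-2-enoyloxy]but-1-en-2-yl}-2-hydroxy-3-methyl-4-(trimethylsilyl)cyclohex-3-en-1-yl (2Z)-2-methylbut-2-enoate | C=C([C@H](C[C@H]1OC1(C)C)OC(=O)/C(C)=C\C)[C@H]1CC([Si](C)(C)C)=C(C)[C@H](O)[C@@H]1OC(=O)/C(C)=C\C
F4 | step 13 | (1R,2R,6R)-2-[(chloroacetyl)oxy]-6-{(3S)-4-[(2R)-3,3-dimethyloxiran-2-yl]-3-[(2Z)-2-methylbut-2-enoyloxy]but-1-en-2-yl}-3-methyl-4-(trimethylsilyl)cyclohex-3-en-1-yl (2Z)-2-methylbut-2-enoate | C=C([C@H](C[C@H]1OC1(C)C)OC(=O)/C(C)=C\C)[C@H]1CC([Si](C)(C)C)=C(C)[C@@H](OC(=O)CCl)[C@@H]1OC(=O)/C(C)=C\C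
F5 | step 11 | (1R,6R)-6-{(3S)-3-({2-[bis(2,2,2-trifluoroethoxy)phosphoryl]propanoyl}oxy)-6-methylhepta-1,5-dien-2-yl}-3-methyl-2-oxo-4-(trimethylsilyl)cyclohex-3-en-1-yl 2-[bis(2,2,2-trifluoroethoxy)phosphoryl]propanoate (epimers at the phosphonate α-carbons) | C=C([C@H](CC=C(C)C)OC(=O)C(C)P(=O)(OCC(F)(F)F)OCC(F)(F)F)[C@H]1CC([Si](C)(C)C)=C(C)C(=O)[C@@H]1OC(=O)C(C)P(=O)(OCC(F)(F)F)OCC(F)(F)F
F6 | step 5 | rac-2-(3,3-dimethoxycyclobutyl)-6-methylhepta-1,5-dien-3-ol | C=C(C(O)CC=C(C)C)C1CC(OC)(OC)C1
F7 | step 5 | 2-(3,3-dimethoxycyclobutyl)-6-methylhepta-1,5-dien-3-one | C=C(C(=O)CC=C(C)C)C1CC(OC)(OC)C1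
A1 | alternative 1 | acyclic dienone with an isopropenyl ketone at C1, C6 silyl ether, allyl group on C5 and the epoxidised, C3′-silylated side chain | C=C([C@H](C[C@H]1OC1(C)C)O[Si](C)(C)C(C)(C)C)[C@@H](CC=C)[C@@H](O[Si](C)(C)C(C)(C)C)C(=O)C(C)=C
A2 | alternative 1 | 6-silyloxy-2-methylcyclohex-2-enone with the epoxidised, C3′-silylated side chain at C5 | C=C([C@H](C[C@H]1OC1(C)C)O[Si](C)(C)C(C)(C)C)[C@H]1CC=C(C)C(=O)[C@@H]1O[Si](C)(C)C(C)(C)C
A3 | alternative 2 | acyclic (E)-allylsilane aldehyde with C6 as CHO, C1 p-methoxybenzyl ether, (Z)-C2=C3 alkene and C3′ silyl ether | O=C[C@H](OCc1ccc(OC)cc1)/C(C)=C\C/C=C(/C[Si](C)(C)C)[C@H](CC=C(C)C)O[Si](C)(C)C(C)(C)C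
A4 | alternative 2 | cyclohexenol with C6 hydroxyl, C1 p-methoxybenzyl ether and the C3′-silylated diene side chain at C5 | C=C([C@H](CC=C(C)C)O[Si](C)(C)C(C)(C)C)[C@H]1CC=C(C)[C@@H](OCc2ccc(OC)cc2)[C@@H]1O
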